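**Strategy.** Everything rests on the ring-fusion bond between the methyl-bearing quaternary carbon (C1) and the ring-fusion CH (C5), common to the cyclopentane and the cycloheptene. If C1 is bonded to the ester carbon C6 instead, the trans-hydroazulene becomes a cis-decalin, available from (S)-Wieland–Miescher ketone. The key step is a pinacol-type 1,2-shift in an all-cis C4,C5,C6-triol 5-mesylate: C1 migrates from the C6 carbinol to C5, which contracts ring B to the cyclopentane, expands ring A to the cycloheptene and leaves the C6 ketone. It exploits that C5 lies between the oxygen-bearing C4 and C6; the bought stereocentre C1 relays C4, C5, C6 and C10.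

Key step: step 9

Remark: atoms keep the daucane numbering of the target in every intermediate (C1 = quaternary C–CH3; C2, C3 = CH2; C4 = C(OH)(i-Pr); C5 = ring-fusion CH; C6 = ester carbon; C7 = CH2; C8 = C–CH3 of the alkene; C9 = alkene CH; C10 = CHOH). β is the face of the C1 methyl, α the opposite face. Ring A is the ring that holds C7–C10, ring B the ring that holds C2–C5. (S)-Wieland–Miescher ketone is taken as purchased enantiopure.

Step 1
Reactants: 1 (S)-Wieland–Miescher ketone
Product: 2 (S)-bis-enone (1 with an added C8=C9 double bond)
Conditions: IBX (1.3 equiv), fluorobenzene–DMSO 2:1, 65 °C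
Reagents that add atoms: none
Why: IBX dehydrogenation of a ketone through its enol: the saturated C10 ketone can enolise only towards C9 and reacts at 65 °C, whereas further dehydrogenation of the ring B enone needs more oxidant and a higher temperature, so the C8=C9 enone should form selectively.

Step 2
Reactants: 2 (S)-bis-enone; 3 methyllithium; 4 chlorotrimethylsilane
Product: 5 C10 trimethylsilyl enol ether with the new C8 methyl (C8 epimers)
Conditions: MeLi (2.2 equiv), CuI (1.1 equiv), Et2O, 0 °C; then 2, TMSCl (2 equiv), THF, −78 °C; Et3N, pentane work-up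
Reagents that add atoms: methyllithium (delivered as Me2CuLi), [Li]C; chlorotrimethylsilane, C[Si](C)(C)Cl
Why: Conjugate addition of a lithium dialkylcuprate with silyl trapping: the unsubstituted β-carbon C8 of the new enone is attacked, the fully substituted β-carbon C6 of the ring B enone is not, and the C8 configuration is irrelevant because C8 becomes sp2 again in step 3.

Step 3
Reactants: 5 C10 trimethylsilyl enol ether
Product: 6 (S)-8-methyl bis-enone
Conditions: Pd(OAc)2 (1.05 equiv), MeCN, 25 °C
Reagents that add atoms: none
Why: Saegusa–Ito oxidation: the silyl enol ether gives the C9 palladium enolate regiospecifically and β-hydride elimination of the C8 hydrogen places the C8=C9 double bond next to the new methyl group.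

Step 4
Reactants: 6 (S)-8-methyl bis-enone; 7 isopropylmagnesium chloride
Product: 8 tertiary allylic alcohol (4β-OH, 4α-isopropyl, C5=C6; C10 enone kept)
Conditions: i-PrMgCl (1.3 equiv), anhydrous CeCl3 (1.4 equiv), THF, −78 °C; aq. NH4Cl
Reagents that add atoms: isopropylmagnesium chloride, CC(C)[Mg]Cl
Why: Organocerium 1,2-addition: the weakly basic reagent adds to the unhindered C4 carbonyl and not to the neopentyl, β-methyl-deactivated C10 carbonyl, and axial attack on the half-chair enone from the α face (as in hydride additions to 3-oxo-4-ene steroids) should place the C4 hydroxyl β, cis to the C1 methyl.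

Step 5
Reactants: 8 tertiary allylic alcohol; 9 osmium tetroxide
Product: 10 all-cis 4β,5β,6β-triol (cis-decalin, C10 enone)
Conditions: OsO4 (1.05 equiv), TMEDA (1.1 equiv), CH2Cl2, −78 °C; then ethylenediamine, 25 °C
Reagents that add atoms: osmium tetroxide, O=[Os](=O)(=O)=O
Why: Hydrogen-bond-directed dihydroxylation with OsO4·TMEDA: in the half-chair with pseudoequatorial isopropyl the pseudoaxial C4–OH binds the reagent and delivers both oxygens to the β face of the electron-rich C5=C6 bond, which sets C5 and C6, gives the cis ring fusion and leaves the electron-poor C8=C9 enone untouched.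

Step 6
Reactants: 10 all-cis triol; 11 methanesulfonyl chloride
Product: 12 5β-mesylate
Conditions: MsCl (1.2 equiv), Et3N (2 equiv), CH2Cl2, −20 °C
Reagents that add atoms: methanesulfonyl chloride, CS(=O)(=O)Cl
Why: Sulfonylation through sulfene reacts only with the single secondary hydroxyl (C5), the two tertiary hydroxyls being inert, and the all-cis triad cannot close an epoxide.

Step 7
Reactants: 12 5β-mesylate
Product: 13 10α-allylic alcohol
Conditions: NaBH4 (1.5 equiv), CeCl3·7H2O (1.2 equiv), MeOH, −40 °C
Reagents that add atoms: none
Why: Luche 1,2-reduction: in the cis-decalin chair with equatorial isopropyl, C5 is axial on ring A and 1,3-diaxial to C10, so hydride should enter from the convex β face and give the 10α-alcohol (trans to the C1 methyl), under conditions too mild to trigger the rearrangement.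

Step 8
Reactants: 13 10α-allylic alcohol; 14 tert-butyldimethylsilyl trifluoromethanesulfonate
Product: 15 10α-O-TBS ether
Conditions: TBSOTf (1.1 equiv), 2,6-lutidine (2 equiv), CH2Cl2, −78 °C
Reagents that add atoms: tert-butyldimethylsilyl trifluoromethanesulfonate, CC(C)(C)[Si](C)(C)OS(=O)(=O)C(F)(F)F
Why: Silylation with a silyl triflate at low temperature is selective for the only secondary hydroxyl and masks O10 for the later acylation.

Step 9
Reactants: 15 10α-O-TBS ether
Product: 16 trans-fused hydroazulenone (C6 ketone, 4β-OH, 5α-H)
Conditions: Et3Al (3.5 equiv), CH2Cl2, −78 → 0 °C; aq. KNaC4H4O6 work-up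
Reagents that add atoms: none
Why: Et3Al turns the tertiary hydroxyls into aluminium alkoxides and activates the mesylate; as the C5–O bond ionises, the C1–C6 σ bond, antiperiplanar to the equatorial mesylate in the ring B chair with equatorial isopropyl, shifts from C6 to C5 while the C6 alkoxide becomes the ketone. The closest known reaction type is the pinacol-type (semipinacol) rearrangement of 2-hydroxy sulfonates promoted by organoaluminium reagents, the classical hydronaphthalene-to-hydroazulene conversion. The cyclopentane closes by a suprafacial 1,2-alkyl shift, an intramolecular backside displacement at C5 through a three-centre transition state (contraction of ring B), and the cycloheptenone arises by the simultaneous one-carbon expansion of ring A. C5 is formed with inversion, so its hydrogen ends up trans to the C1 methyl; C1 migrates with retention and C4 and C10 are untouched, so the trans ring fusion and the cis C4–OH/C1–CH3 relation follow stereospecifically from the all-cis triol. The step needs migration of C1 and not of C7 or C3: C7 is gauche to the leaving group, and the quaternary C1 has a far higher migratory aptitude than the C3 methylene that the C4 alkoxide could push. The all-cis oxygens exclude epoxide formation, and cold, Lewis-acidic, non-basic conditions protect the β-hydroxy ketone and the β,γ-alkene of the product.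

Step 10
Reactants: 16 trans-fused hydroazulenone
Product: 17 6α-alcohol
Conditions: Me4NBH(OAc)3 (5 equiv), MeCN–AcOH 1:1, −30 °C
Reagents that add atoms: none
Why: Evans–Saksena reduction: the C4 hydroxyl exchanges an acetate on boron and delivers hydride intramolecularly to the face of the C6 carbonyl on which O4 lies (the β face of the chair cycloheptenone), which should give the equatorial 6α-alcohol, anti to C4–OH.

Step 11
Reactants: 17 6α-alcohol; 18 4-methoxybenzoyl chloride
Product: 20 target anisoate CNP0211568.1, via 10-O-TBS anisoate 19 (not isolated)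
Conditions: 4-MeOC6H4COCl (1.5 equiv), DMAP (0.3 equiv), Et3N (3 equiv), CH2Cl2, 0 → 35 °C; then HF·pyridine, THF, 0 → 25 °C
Reagents that add atoms: 4-methoxybenzoyl chloride, COc1ccc(C(=O)Cl)cc1
Why: DMAP-catalysed acylation esterifies the only secondary hydroxyl (the tertiary C4–OH does not react), and buffered fluoride then cleaves the silyl ether without touching the aryl ester or the allylic carbinol.

**Compound list**

1 | (S)-Wieland–Miescher ketone, (8aS)-8a-methyl-3,4,8,8a-tetrahydronaphthalene-1,6(2H,7H)-dione (C1 angular, C10 saturated ketone, C4 enone, C5=C6) | C[C@]12CCC(=O)C=C1CCCC2=O | starting material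
2 | (S)-bis-enone: 1 with an additional C8=C9 double bond | C[C@]12CCC(=O)C=C1CC=CC2=O | intermediate
3 | methyllithium | [Li]C | starting material
4 | chlorotrimethylsilane | C[Si](C)(C)Cl | starting material
5 | C10-trimethylsilyloxy C9=C10 enol ether with 8-methyl (both C8 epimers), C4 enone, C1 S | C[C@]12CCC(=O)C=C1CC(C)C=C2O[Si](C)(C)C | intermediate
6 | (S)-8-methyl bis-enone: C10(=O)–C9=C8(CH3) and C4(=O)–C5=C6 | C[C@]12CCC(=O)C=C1CC(C)=CC2=O | intermediate
7 | isopropylmagnesium chloride | CC(C)[Mg]Cl | starting material
8 | 4β-hydroxy-4α-isopropyl C5=C6 allylic alcohol, C10 enone | C[C@]12CC[C@@](O)(C(C)C)C=C1CC(C)=CC2=O | intermediate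
9 | osmium tetroxide | O=[Os](=O)(=O)=O | starting material
10 | all-cis 4β,5β,6β-trihydroxy-4α-isopropyl cis-decalin, C10 enone | O[C@]12CC(C)=CC(=O)[C@@]1(C)CC[C@@](O)(C(C)C)[C@@H]2O | intermediate
11 | methanesulfonyl chloride | CS(=O)(=O)Cl | starting material
12 | 5β-mesylate of 10 | O[C@]12CC(C)=CC(=O)[C@@]1(C)CC[C@@](O)(C(C)C)[C@@H]2OS(C)(=O)=O | intermediate
13 | 10α-hydroxy 5β-mesylate (C8=C9 allylic alcohol) | O[C@]12CC(C)=C[C@@H](O)[C@@]1(C)CC[C@@](O)(C(C)C)[C@@H]2OS(C)(=O)=O | intermediate
14 | tert-butyldimethylsilyl trifluoromethanesulfonate | CC(C)(C)[Si](C)(C)OS(=O)(=O)C(F)(F)F | starting material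
15 | 10α-O-TBS ether of 13 | O[C@]12CC(C)=C[C@@H](O[Si](C)(C)C(C)(C)C)[C@@]1(C)CC[C@@](O)(C(C)C)[C@@H]2OS(C)(=O)=O | intermediate
16 | trans-fused hydroazulenone: C6 ketone, 4β-OH, 4α-isopropyl, 5α-H, 1β-CH3, 10α-OTBS, C8=C9 | O=C1CC(C)=C[C@@H](O[Si](C)(C)C(C)(C)C)[C@@]2(C)CC[C@@](O)(C(C)C)[C@H]12 | intermediate
17 | 6α-alcohol of 16 (4β,6α-diol, 10α-OTBS) | O[C@H]1CC(C)=C[C@@H](O[Si](C)(C)C(C)(C)C)[C@@]2(C)CC[C@@](O)(C(C)C)[C@H]12 | intermediate
18 | 4-methoxybenzoyl chloride | COc1ccc(C(=O)Cl)cc1 | starting material
19 | 10-O-TBS ether of the target | COc1ccc(C(=O)O[C@H]2CC(C)=C[C@@H](O[Si](C)(C)C(C)(C)C)[C@@]3(C)CC[C@@](O)(C(C)C)[C@H]23)cc1 | intermediate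
20 | CNP0211568.1: 4β,10α-dihydroxy-6α-(4-methoxybenzoyloxy)dauc-8-ene (1β-CH3, 5α-H) | COc1ccc(C(=O)O[C@H]2CC(C)=C[C@@H](O)[C@@]3(C)CC[C@@](O)(C(C)C)[C@H]23)cc1 | target

**Step count.** Total: 11 steps. Longest linear sequence: 11 steps (fully linear from 1).

**The three steps most likely to fail**

Step 4. The bulky nucleophile may attack equatorially and give the C4 epimer, or the reagent may enolise the doubly activated C7 methylene. The fallback sets out from 6 and comes back at 10. Luche reduction (NaBH4, CeCl3·7H2O, MeOH, −78 °C) of the unhindered C4 carbonyl, where axial attack of a small hydride is dependable, should give the 4β-allylic alcohol F1. The same OsO4·TMEDA dihydroxylation, now directed by a secondary hydroxyl, should give the all-cis triol with secondary C4–OH F2. Bu2SnO followed by NBS should oxidise the axial, less hindered C4 hydroxyl of the cis-4,5-diol to the α-hydroxy ketone F3. i-PrMgCl/CeCl3 should then add equatorially, chelated to O5 and anti to the axial C6–OH, to give 10.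

Step 7. Hydride may attack from the α face, anti to the C1 methyl, and give the 10β epimer. The fallback sets out from 12 and comes back at 13; it replaces steric approach control by intramolecular delivery. Me4NBH(OAc)3 in MeCN–AcOH reduces only where a bound hydroxyl can deliver hydride; the C6 alkoxyborohydride can reach C10 only from the β face, through the ring-flipped conformer in which O6 is axial on ring A. This should lead to the same 10α-alcohol and makes no new compound.

Step 9. The C4 alkoxide may push the C3 methylene to C5 (contraction to an acylcyclopentane), and the aluminium aldolate of the product may undergo retro-aldol cleavage. The fallback sets out from 15 and comes back at 16. TMS-imidazole should silylate the more accessible tertiary C4–OH to give the C4 trimethylsilyl ether F4. KN(SiMe3)2 (1.05 equiv, THF, −78 → −20 °C, AcOH quench) then forms only the C6 alkoxide, whose alkoxide-accelerated 1,2-shift should give the silylated hydroazulenone F5. PPTS in MeOH at 0 °C removes the trimethylsilyl group to give 16.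

**Further compounds**

F1 | step 4 | 4β-hydroxy C5=C6 allylic alcohol (secondary), C10 enone | C[C@]12CC[C@H](O)C=C1CC(C)=CC2=O
F2 | step 4 | all-cis 4β,5β,6β-triol with secondary C4–OH, C10 enone | O[C@]12CC(C)=CC(=O)[C@@]1(C)CC[C@H](O)[C@@H]2O
F3 | step 4 | 5β,6β-dihydroxy C4 ketone (α-hydroxy ketone), C10 enone | O[C@]12CC(C)=CC(=O)[C@@]1(C)CCC(=O)[C@@H]2O
F0 | step 7 | none | none
F4 | step 9 | C4 trimethylsilyl ether of 15 | O[C@]12CC(C)=C[C@@H](O[Si](C)(C)C(C)(C)C)[C@@]1(C)CC[C@@](O[Si](C)(C)C)(C(C)C)[C@@H]2OS(C)(=O)=O
F5 | step 9 | C4 trimethylsilyl ether of 16 | O=C1CC(C)=C[C@@H](O[Si](C)(C)C(C)(C)C)[C@@]2(C)CC[C@@](O[Si](C)(C)C)(C(C)C)[C@H]12
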